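**Retrosynthetic overview**
- The target comes from the 2-crotonoyl-2-hydroxycycloheptanone fused to the lactone, by OH-directed ketone reduction and then selective O-isobutyrylation.
- That ketol comes from a 1-hydroxycyclohexyl ene-1,2-dione by an α-ketol 1,2-shift of the CHMe ring carbon (six- to seven-membered ring). The dione comes from the all-cis bicyclic keto lactone and a crotonyl diazoketone (diazo aldol, then C=N2 to C=O).
- The keto lactone comes from a hydroxy butenolide by hydrogenation and oxidation. The butenolide comes from ynolate olefination and oxirane opening of a trans-epoxy ketone.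
- The epoxy ketone comes from (S)-4-methylcyclohex-2-enone, which comes from propanal and methyl vinyl ketone (organocatalytic Michael addition and aldol condensation).
- Ring order: six-membered ring A (step 1), γ-lactone ring B (step 3), ring A enlarged to seven members (step 8).

Assumption: locants follow 1-benzofuran and cyclohepta[b]furan numbering, and the (R)-diphenylprolinol ether is taken to give the (S)-aldehyde, the mirror image of the established sense of its (S)-enantiomer.

**Step 1**
Reactants: 1 propanal; 2 but-3-en-2-one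
Product: 4 (S)-4-methylcyclohex-2-en-1-one, via (S)-2-methyl-5-oxohexanal 3 (not isolated)
Conditions: (R)-2-[methoxy(diphenyl)methyl]pyrrolidine (5 mol%), ethyl 3,4-dihydroxybenzoate (20 mol%), neat, 4 °C; then aq. KOH (0.1 M), n-Bu4NOH (cat.), Et2O/THF, 40 °C
Reagents that add atoms: none
Why: Enamine-catalysed asymmetric Michael addition, in which the diarylprolinol ether blocks one enamine face and sets the methyl-bearing centre as S, is followed by an intramolecular aldol condensation that closes ring A.

**Step 2**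
Reactants: 4 (S)-4-methylcyclohex-2-en-1-one
Product: 5 (1R,5S,6R)-5-methyl-7-oxabicyclo[4.1.0]heptan-2-one
Conditions: 30% H2O2, NaOH (cat.), MeOH, 0 °C
Reagents that add atoms: hydrogen peroxide, OO
Why: In this Weitz–Scheffer nucleophilic epoxidation the hydroperoxide adds axially to the β-carbon anti to the neighbouring methyl group, so the oxirane is trans to it.

**Step 3**
Reactants: 5 (1R,5S,6R)-5-methyl-7-oxabicyclo[4.1.0]heptan-2-one; 6 prop-1-yn-1-yllithium
Product: 9 (6S,7R,7aR)-7-hydroxy-3,6-dimethyl-5,6,7,7a-tetrahydro-1-benzofuran-2(4H)-one, via lithium prop-1-yn-1-olate 7 (not isolated), via lithium Z-epoxycyclohexylidenepropanoate 8 (not isolated)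
Conditions: t-BuOOH, LiN(SiMe3)2, THF, −78 °C; add 6, −78 → 0 °C; add 5, 0 °C → rt; then 1 M HCl, rt
Reagents that add atoms: tert-butyl hydroperoxide, CC(C)(C)OO
Why: Ynolate olefination of an α-oxy ketone (β-lactone enolate, then ring opening with the C–O-bearing carbon turning inward) gives the Z-carboxylate, which opens the allylic oxirane carbon 5-exo with inversion, so the lactone oxygen ends up cis to the methyl group and the freed carbinol trans to it.

**Step 4**
Reactants: 9 (6S,7R,7aR)-7-hydroxy-3,6-dimethyl-5,6,7,7a-tetrahydro-1-benzofuran-2(4H)-one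
Product: 10 (3R,3aS,6S,7R,7aR)-7-hydroxy-3,6-dimethylhexahydro-1-benzofuran-2(3H)-one
Conditions: H2 (60 bar), 5% Rh/Al2O3, EtOAc, rt
Reagents that add atoms: none
Why: Heterogeneous syn hydrogenation of the tetrasubstituted butenolide from the convex face that carries H-7a makes H-3, H-3a and H-7a all cis (cis-fused lactone, 3-methyl on the concave side), and rhodium avoids allylic C–O hydrogenolysis.

**Step 5**
Reactants: 10 (3R,3aS,6S,7R,7aR)-7-hydroxy-3,6-dimethylhexahydro-1-benzofuran-2(3H)-one
Product: 11 (3R,3aS,6S,7aR)-3,6-dimethylhexahydro-1-benzofuran-2,7-dione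
Conditions: Dess–Martin periodinane, CH2Cl2, 0 °C → rt; product used without chromatography
Reagents that add atoms: none
Why: Dess–Martin oxidation runs under mild, base-free conditions, so the two epimerisable α-centres (C6 and C7a) of the all-cis keto lactone are kept.

**Step 6**
Reactants: 12 (E)-pent-3-en-2-one
Product: 14 (E)-1-diazopent-3-en-2-one, via (E)-1,1,1-trifluorohept-5-ene-2,4-dione 13 (not isolated)
Conditions: LiN(SiMe3)2, THF, −78 °C; CF3CO2CH2CF3; aq. HCl work-up; then MsN3, Et3N, H2O, MeCN, rt
Reagents that add atoms: methanesulfonyl azide, CS(=O)(=O)N=[N+]=[N-]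
Why: Detrifluoroacetylative (Regitz-type) diazo transfer onto the kinetic enolate position gives the enone diazoketone without the pyrazoline formation seen when enoyl chlorides meet diazomethane, and no stereocentre is formed.

**Step 7**
Reactants: 14 (E)-1-diazopent-3-en-2-one; 11 (3R,3aS,6S,7aR)-3,6-dimethylhexahydro-1-benzofuran-2,7-dione
Product: 16 (3R,3aS,6S,7R,7aR)-7-[(E)-1-diazo-2-oxopent-3-en-1-yl]-7-hydroxy-3,6-dimethylhexahydro-1-benzofuran-2(3H)-one, via lithiated diazoketone 15 (not isolated)
Conditions: 14, LiN(i-Pr)2, THF, −90 °C, 10 min; add 11, −78 °C; AcOH quench at −78 °C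
Reagents that add atoms: none
Why: In this aldol-type 1,2-addition of an α-lithio diazoketone, the methyl group, the lactone oxygen and the lactone carbon all sit on one face of 11, so attack comes from the opposite convex face and places the new tertiary OH cis to these three groups.

**Step 8**
Reactants: 16 (3R,3aS,6S,7R,7aR)-7-[(E)-1-diazo-2-oxopent-3-en-1-yl]-7-hydroxy-3,6-dimethylhexahydro-1-benzofuran-2(3H)-one
Product: 18 (3R,3aS,6S,7R,8aR)-7-[(E)-but-2-enoyl]-7-hydroxy-3,6-dimethylhexahydro-2H-cyclohepta[b]furan-2,8(3H)-dione, via hydroxy enedione 17 (not isolated)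
Conditions: dimethyldioxirane (1.05 equiv, acetone), CH2Cl2, −40 → 0 °C; evaporate; Sc(OTf)3 (10 mol%), 4 Å MS, CH2Cl2, −20 °C → rt
Reagents that add atoms: dimethyldioxirane, CC1(C)OO1
Why: Proposed new method: dimethyldioxirane converts C=N2 into C=O (known), and the resulting 1-hydroxycyclohexyl ene-1,2-dione 17 then undergoes a scandium-templated α-ketol 1,2-shift that enlarges a six- to a seven-membered ring, which has not been shown for this substrate class; trivalent scandium binds the carbinol oxygen and the adjacent carbonyl oxygen in a five-membered chelate (the enone oxygen can complete a tridentate array), the only binding mode that activates the migration terminus, so the two C–O bonds are held syn-periplanar; the electron-richer CHMe ring carbon migrates rather than the acyloxy-bearing one, suprafacially and with retention, which copies the carbinol configuration into the new tertiary carbinol (OH cis to methyl, crotonoyl trans); loss of vicinal-dicarbonyl repulsion and the chelated 2-hydroxy-1,3-diketone should offset the extra ring strain; the closest known reaction types are the Lewis-acid-catalysed α-ketol rearrangement of β-hydroxy-α-dicarbonyls to α-hydroxy-β-dicarbonyls and the D-homoannulation of 17-hydroxy-20-keto steroids.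

**Step 9**
Reactants: 18 (3R,3aS,6S,7R,8aR)-7-[(E)-but-2-enoyl]-7-hydroxy-3,6-dimethylhexahydro-2H-cyclohepta[b]furan-2,8(3H)-dione
Product: 19 (3R,3aS,6S,7S,8S,8aR)-7-[(E)-but-2-enoyl]-7,8-dihydroxy-3,6-dimethyloctahydro-2H-cyclohepta[b]furan-2-one
Conditions: Me4NBH(OAc)3, MeCN/AcOH 1:1, −30 °C
Reagents that add atoms: none
Why: In this hydroxyl-directed (Saksena–Evans) reduction the tertiary OH exchanges onto boron and delivers hydride to its own face of the more electrophilic saturated α-acyloxy ketone, which gives the trans-7,8-diol and leaves the conjugated enone untouched.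

**Step 10**
Reactants: 19 (3R,3aS,6S,7S,8S,8aR)-7-[(E)-but-2-enoyl]-7,8-dihydroxy-3,6-dimethyloctahydro-2H-cyclohepta[b]furan-2-one; 20 2-methylpropanoyl chloride
Product: 21 (3R,3aS,6S,7S,8S,8aR)-7-[(E)-but-2-enoyl]-7-hydroxy-3,6-dimethyl-2-oxooctahydro-2H-cyclohepta[b]furan-8-yl 2-methylpropanoate
Conditions: 20 (1.3 equiv), pyridine, DMAP (cat.), CH2Cl2, 0 °C → rt
Reagents that add atoms: none
Why: DMAP-catalysed acylation esterifies the secondary 8-OH only, because the tertiary α-ketol OH is too hindered and too electron-poor to react, and no stereocentre is touched.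

**Compound list**
1 | propanal | CCC=O | starting material
2 | but-3-en-2-one | CC(=O)C=C | starting material
3 | (S)-2-methyl-5-oxohexanal | C[C@@H](CCC(C)=O)C=O | intermediate
4 | (S)-4-methylcyclohex-2-en-1-one | C[C@H]1CCC(=O)C=C1 | intermediate
5 | (1R,5S,6R)-5-methyl-7-oxabicyclo[4.1.0]heptan-2-one | C[C@H]1CCC(=O)[C@@H]2O[C@H]12 | intermediate
6 | prop-1-yn-1-yllithium | [Li]C#CC | starting material
7 | lithium prop-1-yn-1-olate | CC#C[O-].[Li+] | intermediate
8 | lithium (2Z)-2-[(1S,5S,6R)-5-methyl-7-oxabicyclo[4.1.0]heptan-2-ylidene]propanoate | C[C@H]1CC/C(=C(\C)C(=O)[O-])[C@@H]2O[C@H]12.[Li+] | intermediate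
9 | (6S,7R,7aR)-7-hydroxy-3,6-dimethyl-5,6,7,7a-tetrahydro-1-benzofuran-2(4H)-one | C[C@H]1CCC2=C(C)C(=O)O[C@H]2[C@@H]1O | intermediate
10 | (3R,3aS,6S,7R,7aR)-7-hydroxy-3,6-dimethylhexahydro-1-benzofuran-2(3H)-one | C[C@H]1CC[C@@H]2[C@@H](OC(=O)[C@@H]2C)[C@@H]1O | intermediate
11 | (3R,3aS,6S,7aR)-3,6-dimethylhexahydro-1-benzofuran-2,7-dione | C[C@H]1CC[C@@H]2[C@@H](OC(=O)[C@@H]2C)C1=O | intermediate
12 | (E)-pent-3-en-2-one | C/C=C/C(C)=O | starting material
13 | (E)-1,1,1-trifluorohept-5-ene-2,4-dione | C/C=C/C(=O)CC(=O)C(F)(F)F | intermediate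
14 | (E)-1-diazopent-3-en-2-one | C/C=C/C(=O)C=[N+]=[N-] | intermediate
15 | (E)-1-diazo-1-lithiopent-3-en-2-one | C/C=C/C(=O)C([Li])=[N+]=[N-] | intermediate
16 | (3R,3aS,6S,7R,7aR)-7-[(E)-1-diazo-2-oxopent-3-en-1-yl]-7-hydroxy-3,6-dimethylhexahydro-1-benzofuran-2(3H)-one | C/C=C/C(=O)C(=[N+]=[N-])[C@]1(O)[C@@H](C)CC[C@@H]2[C@H]1OC(=O)[C@@H]2C | intermediate
17 | (E)-1-[(3R,3aS,6S,7S,7aR)-7-hydroxy-3,6-dimethyl-2-oxooctahydro-1-benzofuran-7-yl]pent-3-ene-1,2-dione | C/C=C/C(=O)C(=O)[C@]1(O)[C@@H](C)CC[C@@H]2[C@H]1OC(=O)[C@@H]2C | intermediate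
18 | (3R,3aS,6S,7R,8aR)-7-[(E)-but-2-enoyl]-7-hydroxy-3,6-dimethylhexahydro-2H-cyclohepta[b]furan-2,8(3H)-dione | C/C=C/C(=O)[C@]1(O)[C@@H](C)CC[C@@H]2[C@@H](OC(=O)[C@@H]2C)C1=O | intermediate
19 | (3R,3aS,6S,7S,8S,8aR)-7-[(E)-but-2-enoyl]-7,8-dihydroxy-3,6-dimethyloctahydro-2H-cyclohepta[b]furan-2-one | C/C=C/C(=O)[C@]1(O)[C@@H](C)CC[C@@H]2[C@@H](OC(=O)[C@@H]2C)[C@@H]1O | intermediate
20 | 2-methylpropanoyl chloride | CC(C)C(=O)Cl | starting material
21 | (3R,3aS,6S,7S,8S,8aR)-7-[(E)-but-2-enoyl]-7-hydroxy-3,6-dimethyl-2-oxooctahydro-2H-cyclohepta[b]furan-8-yl 2-methylpropanoate | C/C=C/C(=O)[C@]1(O)[C@@H](C)CC[C@@H]2[C@@H](OC(=O)[C@@H]2C)[C@@H]1OC(=O)C(C)C | target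

**Total step count:** 10
**Longest linear sequence:** 9 (steps 1–5 and 7–10; step 6 is the side branch). No protecting groups are used.

**Three steps most likely to fail**

**Step 8 (the new step).**
- Risks: the six-to-seven equilibrium may not lie far enough on the product side. The acyloxy-bearing ring carbon may migrate instead of the CHMe carbon. A non-chelated anti conformer would give the C7 epimer.
- Fallback from 16 back to 18, known chemistry: Rh2(OAc)4 (1 mol%) in CH2Cl2 triggers the established carbenoid 1,2-alkyl shift of α-diazo-β-hydroxy ketones. This gives the ring-enlarged 2-crotonoylcycloheptanone F2, largely enolised at C7.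
- The enolate of F2 (KN(SiMe3)2, THF, −78 °C) is then hydroxylated with the enantiomer of (camphorylsulfonyl)oxaziridine that delivers oxygen to the face carrying the 6-methyl group.
- The substrate bias opposes this facial delivery, so 18 would have to be separated from its C7 epimer.

**Step 3.**
- Risks: the ynolate is made in the presence of t-BuOLi. The Z-selective ring opening and the in-plane opening of the oxirane by the carboxylate have not been tested on an α,β-epoxy ketone.
- Fallback from 5 back to 9: Horner–Wadsworth–Emmons olefination of 5 with trimethyl 2-phosphonopropionate and NaH in THF. After separation from the E isomer this gives methyl (2Z)-2-[(1S,5S,6R)-5-methyl-7-oxabicyclo[4.1.0]heptan-2-ylidene]propanoate F1.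
- CF3CO2H/H2O then promotes attack of the ester carbonyl on the allylic oxirane carbon with inversion, and loss of methanol gives 9. This costs one extra step.

**Step 9.**
- Risks: both polar Felkin–Anh effects (7-OH and 8a-O) favour hydride attack from the wrong face. The five-membered delivery geometry is less well precedented than the six-membered one.
- Fallback from 18 back to 19, covalent tethering of the hydride: ClSiHMe2, Et3N and DMAP give the 7-O-dimethylsilyl ether of 18 F3.
- SnCl4 in CH2Cl2 at −78 °C induces intramolecular hydrosilylation of the ring ketone from the face of the tether. This gives the 7,8-O-dimethylsilanediyl derivative of 19 F4.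
- HF·pyridine in THF then releases 19.

**Further compounds**
F1 | step 3 | methyl (2Z)-2-[(1S,5S,6R)-5-methyl-7-oxabicyclo[4.1.0]heptan-2-ylidene]propanoate | C[C@H]1CC/C(=C(\C)C(=O)OC)[C@@H]2O[C@H]12
F2 | step 8 | (3R,3aS,6S,8aR)-7-[(E)-but-2-enoyl]-3,6-dimethylhexahydro-2H-cyclohepta[b]furan-2,8(3H)-dione (C7 enolisable, not defined) | C/C=C/C(=O)C1[C@@H](C)CC[C@@H]2[C@@H](OC(=O)[C@@H]2C)C1=O
F3 | step 9 | (3R,3aS,6S,7R,8aR)-7-[(E)-but-2-enoyl]-7-[(dimethylsilyl)oxy]-3,6-dimethylhexahydro-2H-cyclohepta[b]furan-2,8(3H)-dione | C/C=C/C(=O)[C@]1(O[SiH](C)C)[C@@H](C)CC[C@@H]2[C@@H](OC(=O)[C@@H]2C)C1=O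
F4 | step 9 | 7,8-O-dimethylsilanediyl derivative of 19 | C/C=C/C(=O)[C@@]12O[Si](C)(C)O[C@H]1[C@@H]1OC(=O)[C@H](C)[C@@H]1CC[C@@H]2C
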